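**Retrosynthetic overview**
- The imidazoledione ring is made separately and attached last, by C–N condensation of a protected 2-aminoimidazole with silyl-activated 1-methylparabanic acid; global desilylation then gives the target.
- The 2-amino group comes from C2 lithiation, azide transfer and reduction of a 1-methyl-4,5-disubstituted imidazole.
- The imidazole ring (the first ring formed) comes from Marckwald closure of an α-amino ketone with methyl isothiocyanate, which places N–Me on the former ketone carbon; the sulfur is then removed.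
- The α-amino ketone comes from a Weinreb amide and a 4-(silyloxy)benzyl Grignard reagent.
- Key C–C bond: auxiliary-controlled boron aldol of a chloroacetyl imide with 4-methoxybenzaldehyde sets the (R)-carbinol; Cl is then exchanged for N3 and carried on as NHBoc.

Assumption: the single stereocentre is (R) (CIP order O > imidazolyl C > aryl C > H, read from the given SMILES); the amino-bearing carbon next to it becomes aromatic, so its configuration is irrelevant.

**Route**

Step 1
Reactants: 1 (S)-4-benzyl-1,3-oxazolidin-2-one; 2 chloroacetyl chloride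
Product: 3 (S)-4-benzyl-3-(2-chloroacetyl)-1,3-oxazolidin-2-one
Conditions: n-BuLi, THF, −78 °C; then 2, −78 → 0 °C
Reagents that add atoms: none
Why: N-acylation of the lithiated oxazolidinone by the acid chloride is fast at −78 °C and leaves the alkyl chloride untouched.

Step 2
Reactants: 3 (S)-4-benzyl-3-(2-chloroacetyl)-1,3-oxazolidin-2-one; 4 4-methoxybenzaldehyde
Product: 6 (S)-4-benzyl-3-[(2S,3R)-2-chloro-3-hydroxy-3-(4-methoxyphenyl)propanoyl]-1,3-oxazolidin-2-one, via boron enolate 5 (not isolated)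
Conditions: Bu2BOTf, Et3N, CH2Cl2, −78 → 0 °C; 4, −78 → 0 °C; then pH 7 buffer, MeOH, 30% H2O2, 0 °C
Reagents that add atoms: none
Why: Evans syn aldol: the Z-dibutylboron enolate reacts through a Zimmerman–Traxler chair with the benzyl group of the auxiliary shielding one face, giving the (2S,3R) chlorohydrin whose C3 is the (R)-carbinol of the target.

Step 3
Reactants: 6 (S)-4-benzyl-3-[(2S,3R)-2-chloro-3-hydroxy-3-(4-methoxyphenyl)propanoyl]-1,3-oxazolidin-2-one
Product: 7 (S)-3-[(2R,3R)-2-azido-3-hydroxy-3-(4-methoxyphenyl)propanoyl]-4-benzyl-1,3-oxazolidin-2-one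
Conditions: NaN3, DMF, rt
Reagents that add atoms: sodium azide [Na+].[N-]=[N+]=[N-]
Why: SN2 displacement of the activated α-chloride by the non-basic azide ion inverts C2 only; the carbinol carbon is not involved.

Step 4
Reactants: 7 (S)-3-[(2R,3R)-2-azido-3-hydroxy-3-(4-methoxyphenyl)propanoyl]-4-benzyl-1,3-oxazolidin-2-one
Product: 8 (2R,3R)-2-azido-3-hydroxy-N-methoxy-3-(4-methoxyphenyl)-N-methylpropanamide
Conditions: MeNHOMe·HCl, AlMe3, CH2Cl2, −15 → 0 °C; aq work-up
Reagents that add atoms: N,O-dimethylhydroxylamine hydrochloride CNOC.Cl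
Why: Weinreb transamidation: the aluminium amide is delivered to the exocyclic imide carbonyl by the free β-hydroxyl, releasing the auxiliary for recovery.

Step 5
Reactants: 8 (2R,3R)-2-azido-3-hydroxy-N-methoxy-3-(4-methoxyphenyl)-N-methylpropanamide
Product: 9 (2R,3R)-2-azido-3-[(tert-butyldimethylsilyl)oxy]-N-methoxy-3-(4-methoxyphenyl)-N-methylpropanamide
Conditions: TBSOTf, 2,6-lutidine, CH2Cl2, −78 → 0 °C
Reagents that add atoms: tert-butyldimethylsilyl trifluoromethanesulfonate CC(C)(C)[Si](C)(C)OS(=O)(=O)C(F)(F)F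
Why: O-silylation under buffered conditions blocks retro-aldol in later basic steps without touching the C–O stereocentre.

Step 6
Reactants: 9 (2R,3R)-2-azido-3-[(tert-butyldimethylsilyl)oxy]-N-methoxy-3-(4-methoxyphenyl)-N-methylpropanamide
Product: 11 tert-butyl N-[(2R,3R)-3-[(tert-butyldimethylsilyl)oxy]-1-[methoxy(methyl)amino]-3-(4-methoxyphenyl)-1-oxopropan-2-yl]carbamate, via free amine 10 (not isolated)
Conditions: PMe3, THF/H2O, rt; then Boc2O, Et3N, rt
Reagents that add atoms: di-tert-butyl dicarbonate CC(C)(C)OC(=O)OC(=O)OC(C)(C)C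
Why: Staudinger reduction is neutral and spares the benzylic silyl ether and the N–O bond, and in-flask carbamoylation gives a carbamate that tolerates the Grignard step.

Step 7
Reactants: 12 4-hydroxybenzaldehyde
Product: 13 4-[(triisopropylsilyl)oxy]benzaldehyde
Conditions: TIPSCl, imidazole, DMF, rt
Reagents that add atoms: triisopropylsilyl chloride CC(C)[Si](Cl)(C(C)C)C(C)C
Why: Imidazole-catalysed phenol silylation installs a bulky aryl silyl ether that later survives organomagnesium, organolithium and acid.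

Step 8
Reactants: 13 4-[(triisopropylsilyl)oxy]benzaldehyde
Product: 14 {4-[(triisopropylsilyl)oxy]phenyl}methanol
Conditions: NaBH4, MeOH, 0 °C
Reagents that add atoms: none
Why: Hydride reduction of the aldehyde is chemoselective and the silyl ether is inert.

Step 9
Reactants: 14 {4-[(triisopropylsilyl)oxy]phenyl}methanol
Product: 15 [4-(chloromethyl)phenoxy]triisopropylsilane
Conditions: SOCl2, pyridine, CH2Cl2, 0 °C
Reagents that add atoms: thionyl chloride O=S(Cl)Cl
Why: Deoxychlorination through the chlorosulfite is rapid for an electron-rich benzylic alcohol, and pyridine traps the HCl.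

Step 10
Reactants: 11 tert-butyl N-[(2R,3R)-3-[(tert-butyldimethylsilyl)oxy]-1-[methoxy(methyl)amino]-3-(4-methoxyphenyl)-1-oxopropan-2-yl]carbamate; 15 [4-(chloromethyl)phenoxy]triisopropylsilane
Product: 17 tert-butyl N-[(1R,2R)-1-[(tert-butyldimethylsilyl)oxy]-1-(4-methoxyphenyl)-3-oxo-4-{4-[(triisopropylsilyl)oxy]phenyl}butan-2-yl]carbamate, via Grignard reagent 16 (not isolated)
Conditions: 15 (3 equiv), Mg, THF, 0 °C → rt; then 11, −20 → 0 °C; aq work-up
Reagents that add atoms: none
Why: Weinreb ketone synthesis: the first equivalent deprotonates the carbamate N–H (protecting the α-C–H), and the chelated tetrahedral adduct releases the ketone only on work-up, so there is no over-addition.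

Step 11
Reactants: 17 tert-butyl N-[(1R,2R)-1-[(tert-butyldimethylsilyl)oxy]-1-(4-methoxyphenyl)-3-oxo-4-{4-[(triisopropylsilyl)oxy]phenyl}butan-2-yl]carbamate
Product: 18 (1R,2R)-1-[(tert-butyldimethylsilyl)oxy]-1-(4-methoxyphenyl)-3-oxo-4-{4-[(triisopropylsilyl)oxy]phenyl}butan-2-aminium trifluoroacetate
Conditions: TFA/CH2Cl2 (1:4), 0 °C, 1 h; evaporate with toluene
Reagents that add atoms: trifluoroacetic acid OC(=O)C(F)(F)F
Why: Acidolytic carbamate cleavage gives the α-amino ketone as a salt that cannot self-condense, and the adjacent ammonium and ketone disfavour ionisation of the benzylic silyl ether.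

Step 12
Reactants: 18 (1R,2R)-1-[(tert-butyldimethylsilyl)oxy]-1-(4-methoxyphenyl)-3-oxo-4-{4-[(triisopropylsilyl)oxy]phenyl}butan-2-aminium trifluoroacetate; 19 methyl isothiocyanate
Product: 21 4-[(R)-[(tert-butyldimethylsilyl)oxy](4-methoxyphenyl)methyl]-1-methyl-5-{4-[(triisopropylsilyl)oxy]benzyl}-1,3-dihydro-2H-imidazole-2-thione, via thiourea 20 (not isolated)
Conditions: 19, Et3N, EtOH, 0 °C → rt; then AcOH, 50 °C
Reagents that add atoms: none
Why: Marckwald imidazole synthesis: only the NHMe nitrogen of the thiourea can reach the ketone, so cyclodehydration places N–Me next to the benzyl-bearing carbon, and aromatisation removes the irrelevant α-stereocentre.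

Step 13
Reactants: 21 4-[(R)-[(tert-butyldimethylsilyl)oxy](4-methoxyphenyl)methyl]-1-methyl-5-{4-[(triisopropylsilyl)oxy]benzyl}-1,3-dihydro-2H-imidazole-2-thione
Product: 22 4-[(R)-[(tert-butyldimethylsilyl)oxy](4-methoxyphenyl)methyl]-1-methyl-5-{4-[(triisopropylsilyl)oxy]benzyl}-1H-imidazole
Conditions: Raney Ni (acetone-deactivated), EtOH, rt
Reagents that add atoms: none
Why: Reductive desulfurisation of the cyclic thiourea leaves the aromatic imidazole with C2–H, and at room temperature the silyl ethers are not hydrogenolysed.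

Step 14
Reactants: 22 4-[(R)-[(tert-butyldimethylsilyl)oxy](4-methoxyphenyl)methyl]-1-methyl-5-{4-[(triisopropylsilyl)oxy]benzyl}-1H-imidazole
Product: 24 2-azido-4-[(R)-[(tert-butyldimethylsilyl)oxy](4-methoxyphenyl)methyl]-1-methyl-5-{4-[(triisopropylsilyl)oxy]benzyl}-1H-imidazole, via 2-lithioimidazole 23 (not isolated)
Conditions: n-BuLi, THF, −78 °C, 30 min; then TsN3, −78 °C → rt
Reagents that add atoms: 4-methylbenzenesulfonyl azide Cc1ccc(cc1)S(=O)(=O)N=[N+]=[N-]
Why: Electrophilic azidation: C2–H between the two nitrogens is the kinetically most acidic site, and the 2-lithio species attacks the terminal nitrogen of the sulfonyl azide, the triazenide then expelling sulfinate.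

Step 15
Reactants: 24 2-azido-4-[(R)-[(tert-butyldimethylsilyl)oxy](4-methoxyphenyl)methyl]-1-methyl-5-{4-[(triisopropylsilyl)oxy]benzyl}-1H-imidazole
Product: 25 4-[(R)-[(tert-butyldimethylsilyl)oxy](4-methoxyphenyl)methyl]-1-methyl-5-{4-[(triisopropylsilyl)oxy]benzyl}-1H-imidazol-2-amine
Conditions: propane-1,3-dithiol, Et3N, MeOH, rt
Reagents that add atoms: none
Why: Thiol-mediated azide reduction is neutral to weakly basic and non-hydrogenolytic, so the doubly benzylic C–O bond is safe.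

Step 16
Reactants: 26 N-methylurea; 27 oxalyl chloride
Product: 28 1-methylimidazolidine-2,4,5-trione
Conditions: THF, 0 °C → reflux
Reagents that add atoms: none
Why: Cyclocondensation by double N-acylation of the urea with the bis-acid chloride closes the five-membered trione.

Step 17
Reactants: 25 4-[(R)-[(tert-butyldimethylsilyl)oxy](4-methoxyphenyl)methyl]-1-methyl-5-{4-[(triisopropylsilyl)oxy]benzyl}-1H-imidazol-2-amine; 28 1-methylimidazolidine-2,4,5-trione
Product: 30 4-({4-[(R)-[(tert-butyldimethylsilyl)oxy](4-methoxyphenyl)methyl]-1-methyl-5-{4-[(triisopropylsilyl)oxy]benzyl}-1H-imidazol-2-yl}amino)-1-methyl-1H-imidazole-2,5-dione, via silyl imidate 29 (not isolated)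
Conditions: 28, N,O-bis(trimethylsilyl)acetamide, MeCN, 80 °C, 1 h; then 25, toluene, 110 °C; MeOH work-up
Reagents that add atoms: none
Why: Addition–elimination condensation: O-silylation activates the carbonyl next to N–H, and the exocyclic amine displaces silanolate there, giving the 4-amino-imidazole-2,5-dione regiochemistry of the naamidine family.

Step 18
Reactants: 30 4-({4-[(R)-[(tert-butyldimethylsilyl)oxy](4-methoxyphenyl)methyl]-1-methyl-5-{4-[(triisopropylsilyl)oxy]benzyl}-1H-imidazol-2-yl}amino)-1-methyl-1H-imidazole-2,5-dione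
Product: 31 4-({5-(4-hydroxybenzyl)-4-[(R)-hydroxy(4-methoxyphenyl)methyl]-1-methyl-1H-imidazol-2-yl}amino)-1-methyl-1H-imidazole-2,5-dione
Conditions: TBAF, AcOH (1:1), THF, 0 °C → rt
Reagents that add atoms: none
Why: Fluoride-mediated desilylation cleaves both Si–O bonds, and the acetic acid buffer protects the base-sensitive imidazoledione and avoids ionising the (R)-carbinol.

**Compound list**

1 | (S)-4-benzyl-1,3-oxazolidin-2-one | O=C1N[C@@H](Cc2ccccc2)CO1 | starting material
2 | chloroacetyl chloride | ClCC(Cl)=O | starting material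
3 | (S)-4-benzyl-3-(2-chloroacetyl)-1,3-oxazolidin-2-one | ClCC(=O)N1[C@@H](Cc2ccccc2)COC1=O | intermediate
4 | 4-methoxybenzaldehyde | COc1ccc(C=O)cc1 | starting material
5 | (Z)-dibutylboron enolate of 3 | Cl/C=C(\OB(CCCC)CCCC)N1[C@@H](Cc2ccccc2)COC1=O | intermediate
6 | (S)-4-benzyl-3-[(2S,3R)-2-chloro-3-hydroxy-3-(4-methoxyphenyl)propanoyl]-1,3-oxazolidin-2-one | COc1ccc([C@@H](O)[C@H](Cl)C(=O)N2[C@@H](Cc3ccccc3)COC2=O)cc1 | intermediate
7 | (S)-3-[(2R,3R)-2-azido-3-hydroxy-3-(4-methoxyphenyl)propanoyl]-4-benzyl-1,3-oxazolidin-2-one | COc1ccc([C@@H](O)[C@@H](N=[N+]=[N-])C(=O)N2[C@@H](Cc3ccccc3)COC2=O)cc1 | intermediate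
8 | (2R,3R)-2-azido-3-hydroxy-N-methoxy-3-(4-methoxyphenyl)-N-methylpropanamide | COc1ccc([C@@H](O)[C@@H](N=[N+]=[N-])C(=O)N(C)OC)cc1 | intermediate
9 | (2R,3R)-2-azido-3-[(tert-butyldimethylsilyl)oxy]-N-methoxy-3-(4-methoxyphenyl)-N-methylpropanamide | COc1ccc([C@@H](O[Si](C)(C)C(C)(C)C)[C@@H](N=[N+]=[N-])C(=O)N(C)OC)cc1 | intermediate
10 | (2R,3R)-2-amino-3-[(tert-butyldimethylsilyl)oxy]-N-methoxy-3-(4-methoxyphenyl)-N-methylpropanamide | COc1ccc([C@@H](O[Si](C)(C)C(C)(C)C)[C@@H](N)C(=O)N(C)OC)cc1 | intermediate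
11 | tert-butyl N-[(2R,3R)-3-[(tert-butyldimethylsilyl)oxy]-1-[methoxy(methyl)amino]-3-(4-methoxyphenyl)-1-oxopropan-2-yl]carbamate | COc1ccc([C@@H](O[Si](C)(C)C(C)(C)C)[C@@H](NC(=O)OC(C)(C)C)C(=O)N(C)OC)cc1 | intermediate
12 | 4-hydroxybenzaldehyde | O=Cc1ccc(O)cc1 | starting material
13 | 4-[(triisopropylsilyl)oxy]benzaldehyde | O=Cc1ccc(O[Si](C(C)C)(C(C)C)C(C)C)cc1 | intermediate
14 | {4-[(triisopropylsilyl)oxy]phenyl}methanol | OCc1ccc(O[Si](C(C)C)(C(C)C)C(C)C)cc1 | intermediate
15 | [4-(chloromethyl)phenoxy]triisopropylsilane | ClCc1ccc(O[Si](C(C)C)(C(C)C)C(C)C)cc1 | intermediate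
16 | {4-[(triisopropylsilyl)oxy]benzyl}magnesium chloride | Cl[Mg]Cc1ccc(O[Si](C(C)C)(C(C)C)C(C)C)cc1 | intermediate
17 | tert-butyl N-[(1R,2R)-1-[(tert-butyldimethylsilyl)oxy]-1-(4-methoxyphenyl)-3-oxo-4-{4-[(triisopropylsilyl)oxy]phenyl}butan-2-yl]carbamate | COc1ccc([C@@H](O[Si](C)(C)C(C)(C)C)[C@@H](NC(=O)OC(C)(C)C)C(=O)Cc2ccc(O[Si](C(C)C)(C(C)C)C(C)C)cc2)cc1 | intermediate
18 | (1R,2R)-1-[(tert-butyldimethylsilyl)oxy]-1-(4-methoxyphenyl)-3-oxo-4-{4-[(triisopropylsilyl)oxy]phenyl}butan-2-aminium trifluoroacetate | COc1ccc([C@@H](O[Si](C)(C)C(C)(C)C)[C@@H]([NH3+])C(=O)Cc2ccc(O[Si](C(C)C)(C(C)C)C(C)C)cc2)cc1.[O-]C(=O)C(F)(F)F | intermediate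
19 | methyl isothiocyanate | CN=C=S | starting material
20 | 1-[(1R,2R)-1-[(tert-butyldimethylsilyl)oxy]-1-(4-methoxyphenyl)-3-oxo-4-{4-[(triisopropylsilyl)oxy]phenyl}butan-2-yl]-3-methylthiourea | COc1ccc([C@@H](O[Si](C)(C)C(C)(C)C)[C@@H](NC(=S)NC)C(=O)Cc2ccc(O[Si](C(C)C)(C(C)C)C(C)C)cc2)cc1 | intermediate
21 | 4-[(R)-[(tert-butyldimethylsilyl)oxy](4-methoxyphenyl)methyl]-1-methyl-5-{4-[(triisopropylsilyl)oxy]benzyl}-1,3-dihydro-2H-imidazole-2-thione | COc1ccc([C@@H](O[Si](C)(C)C(C)(C)C)c2[nH]c(=S)n(C)c2Cc2ccc(O[Si](C(C)C)(C(C)C)C(C)C)cc2)cc1 | intermediate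
22 | 4-[(R)-[(tert-butyldimethylsilyl)oxy](4-methoxyphenyl)methyl]-1-methyl-5-{4-[(triisopropylsilyl)oxy]benzyl}-1H-imidazole | COc1ccc([C@@H](O[Si](C)(C)C(C)(C)C)c2ncn(C)c2Cc2ccc(O[Si](C(C)C)(C(C)C)C(C)C)cc2)cc1 | intermediate
23 | 2-lithio derivative of 22 | COc1ccc([C@@H](O[Si](C)(C)C(C)(C)C)c2nc([Li])n(C)c2Cc2ccc(O[Si](C(C)C)(C(C)C)C(C)C)cc2)cc1 | intermediate
24 | 2-azido-4-[(R)-[(tert-butyldimethylsilyl)oxy](4-methoxyphenyl)methyl]-1-methyl-5-{4-[(triisopropylsilyl)oxy]benzyl}-1H-imidazole | COc1ccc([C@@H](O[Si](C)(C)C(C)(C)C)c2nc(N=[N+]=[N-])n(C)c2Cc2ccc(O[Si](C(C)C)(C(C)C)C(C)C)cc2)cc1 | intermediate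
25 | 4-[(R)-[(tert-butyldimethylsilyl)oxy](4-methoxyphenyl)methyl]-1-methyl-5-{4-[(triisopropylsilyl)oxy]benzyl}-1H-imidazol-2-amine | COc1ccc([C@@H](O[Si](C)(C)C(C)(C)C)c2nc(N)n(C)c2Cc2ccc(O[Si](C(C)C)(C(C)C)C(C)C)cc2)cc1 | intermediate
26 | N-methylurea | CNC(N)=O | starting material
27 | oxalyl chloride | O=C(Cl)C(Cl)=O | starting material
28 | 1-methylimidazolidine-2,4,5-trione | CN1C(=O)NC(=O)C1=O | intermediate
29 | 1-methyl-4-[(trimethylsilyl)oxy]-1H-imidazole-2,5-dione | CN1C(=O)N=C(O[Si](C)(C)C)C1=O | intermediate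
30 | 4-({4-[(R)-[(tert-butyldimethylsilyl)oxy](4-methoxyphenyl)methyl]-1-methyl-5-{4-[(triisopropylsilyl)oxy]benzyl}-1H-imidazol-2-yl}amino)-1-methyl-1H-imidazole-2,5-dione | COc1ccc([C@@H](O[Si](C)(C)C(C)(C)C)c2nc(NC3=NC(=O)N(C)C3=O)n(C)c2Cc2ccc(O[Si](C(C)C)(C(C)C)C(C)C)cc2)cc1 | intermediate
31 | 4-({5-(4-hydroxybenzyl)-4-[(R)-hydroxy(4-methoxyphenyl)methyl]-1-methyl-1H-imidazol-2-yl}amino)-1-methyl-1H-imidazole-2,5-dione | COc1ccc([C@@H](O)c2nc(NC3=NC(=O)N(C)C3=O)n(C)c2Cc2ccc(O)cc2)cc1 | target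

**Totals**
- Total step count: 18.
- Longest linear sequence: 14 steps (steps 1–6, 10–15, 17, 18, from 1 to 31). Side branches are steps 7–9 and step 16.

**Three steps most likely to fail, with fallbacks**

Step 12 (Marckwald closure). The weak acid and warming needed for dehydration could ionise or eliminate the p-methoxybenzylic silyl ether, and the thiourea can also close through sulfur. The fallback sets out from 18 and comes back at 22, so it also bypasses step 13. Compound 18 is N-formylated with acetic formic anhydride and i-Pr2NEt in CH2Cl2 at 0 °C to give the formamide F1. F1 is heated with MeNH2 and AcOH in EtOH in a sealed tube at 70 °C; the N-methyl enamine formed at the ketone closes onto the formyl carbon and dehydrates to 22. The formyl carbon becomes C2 and the regiochemistry is again fixed, because only two nitrogens are present.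

Step 14 (C2 lithiation and azide transfer). Competing deprotonation at the benzylic positions or poor azide transfer would lower the yield. The fallback sets out from 18 and comes back at 25, replacing steps 12–15. Compound 18 is guanylated with allyl N-(methylcarbamothioyl)carbamate, EDCI and i-Pr2NEt in DMF to give the allyloxycarbonyl-protected N-methylguanidine ketone F2. In F2 only the NHMe nitrogen is nucleophilic enough to attack the ketone, so cyclodehydration with catalytic AcOH at 40 °C gives the allyl carbamate of the 2-aminoimidazole F3. Pd(PPh3)4 and morpholine in THF then remove the allyl carbamate under neutral conditions to give 25.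

Step 17 (condensation with silylated 1-methylparabanic acid). The hindered amine at 110 °C may react slowly, give bis-adducts or lose optical purity at the carbinol. The fallback sets out from 25 and comes back at 30, building the imidazoledione ring in place. Compound 25 is condensed with ethyl 2-ethoxy-2-iminoacetate in EtOH at rt to give the amidino ester F4. F4 is N-carbamoylated with methyl isocyanate and Et3N in THF, and the resulting N-methylurea nitrogen closes onto the ethyl ester at rt to 50 °C to give 30.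

**Further compounds**

F1 | step 12 | N-[(1R,2R)-1-[(tert-butyldimethylsilyl)oxy]-1-(4-methoxyphenyl)-3-oxo-4-{4-[(triisopropylsilyl)oxy]phenyl}butan-2-yl]formamide | COc1ccc([C@@H](O[Si](C)(C)C(C)(C)C)[C@@H](NC=O)C(=O)Cc2ccc(O[Si](C(C)C)(C(C)C)C(C)C)cc2)cc1
F2 | step 14 | allyl N-[{[(1R,2R)-1-[(tert-butyldimethylsilyl)oxy]-1-(4-methoxyphenyl)-3-oxo-4-{4-[(triisopropylsilyl)oxy]phenyl}butan-2-yl]amino}(methylamino)methylidene]carbamate | COc1ccc([C@@H](O[Si](C)(C)C(C)(C)C)[C@@H](NC(NC)=NC(=O)OCC=C)C(=O)Cc2ccc(O[Si](C(C)C)(C(C)C)C(C)C)cc2)cc1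
F3 | step 14 | allyl N-{4-[(R)-[(tert-butyldimethylsilyl)oxy](4-methoxyphenyl)methyl]-1-methyl-5-{4-[(triisopropylsilyl)oxy]benzyl}-1H-imidazol-2-yl}carbamate | COc1ccc([C@@H](O[Si](C)(C)C(C)(C)C)c2nc(NC(=O)OCC=C)n(C)c2Cc2ccc(O[Si](C(C)C)(C(C)C)C(C)C)cc2)cc1
F4 | step 17 | ethyl 2-amino-2-({4-[(R)-[(tert-butyldimethylsilyl)oxy](4-methoxyphenyl)methyl]-1-methyl-5-{4-[(triisopropylsilyl)oxy]benzyl}-1H-imidazol-2-yl}imino)acetate | COc1ccc([C@@H](O[Si](C)(C)C(C)(C)C)c2nc(N=C(N)C(=O)OCC)n(C)c2Cc2ccc(O[Si](C(C)C)(C(C)C)C(C)C)cc2)cc1
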